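**Retrosynthetic overview**
- The phenol is unmasked last by O-demethylation of pentabromopseudilin methyl ether.
- The pyrrole C5–Br is traced back to a lactam C=O (deoxybromination with aromatisation), so the pyrrole becomes aromatic only in the penultimate step.
- The aryl–pyrrole C–C bond is cut to 2,4-dibromoanisole (C6–H) and a 3,4-dibromo-5-hydroxy-3-pyrrolin-2-one, joined by a new N-acyliminium aza-Friedel–Crafts reaction.
- The hydroxy lactam comes from mono-reduction of commercial 2,3-dibromomaleimide.
- Ring order: the benzene ring and the C4N ring are both bought intact; four of the five bromines come with the building blocks and the fifth from POBr3, so no electrophilic bromination is needed.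

Assumption: the target has no stereocentre (it is achiral), so "single enantiomer" is met by the compound itself; the sp3 centres of the lactam intermediates are racemic and are erased on aromatisation.

**Step 1**
Reactants: 1 2,3-dibromomaleimide (3,4-dibromo-1H-pyrrole-2,5-dione)
Product: 2 3,4-dibromo-5-hydroxy-1,5-dihydro-2H-pyrrol-2-one (racemic)
Conditions: NaBH4 (1.0 equiv), CeCl3·7H2O (1.1 equiv), MeOH/THF 1:1, −30 °C, 30 min; aq. NH4Cl
Reagents that add atoms: none
Why: Luche-type 1,2-reduction of one of the two equivalent imide carbonyls to the hydroxy lactam, in which Ce(III) activates C=O, suppresses conjugate hydride addition/debromination and keeps the medium non-basic, and the low temperature stops reduction at the cyclic hemiaminal; the new C5 centre is racemic and is removed in step 3.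

**Step 2**
Reactants: 2 3,4-dibromo-5-hydroxy-1,5-dihydro-2H-pyrrol-2-one (racemic), 3 2,4-dibromoanisole (2,4-dibromo-1-methoxybenzene)
Product: 5 3,4-dibromo-5-(3,5-dibromo-2-methoxyphenyl)-1,5-dihydro-2H-pyrrol-2-one (racemic), via N-acyliminium triflate 4 (not isolated)
Conditions: TfOH (1.5 equiv), 3 (2.0 equiv), HFIP, 0 °C → rt, 12 h
Reagents that add atoms: none
Why: Proposed new method: acid ionisation of the N,O-hemiaminal gives the cross-conjugated, 4π-destabilised and therefore very electrophilic 2-oxo-2H-pyrrolium ion 4, which is attacked at its iminium carbon (C5, not the hindered Br-bearing C3) by the only OMe-activated free position of 3 (C6, ortho; the para and other ortho sites carry Br), with HFIP stabilising the cation and the Wheland intermediate, so that the hydroxy lactam serves as a "3,4,5-tribromopyrrol-2-yl cation" surrogate that forms the biaryl C–C bond with two ring bromines already in place; the closest known reaction type is the Tscherniac–Einhorn amidoalkylation / N-acyliminium aza-Friedel–Crafts arylation of hydroxy lactams, which has not been shown for an N–H 3,4-dihalo-5-hydroxy-3-pyrrolin-2-one or with a deactivated dihaloanisole as π-nucleophile; the new C5 centre is racemic and is erased in step 3.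

**Step 3**
Reactants: 5 3,4-dibromo-5-(3,5-dibromo-2-methoxyphenyl)-1,5-dihydro-2H-pyrrol-2-one (racemic)
Product: 8 2,3,4-tribromo-5-(3,5-dibromo-2-methoxyphenyl)-1H-pyrrole, via O-phosphoryl iminium bromide 6 (not isolated), via bromo-2H-pyrrole 7 (not isolated)
Conditions: POBr3 (2.5 equiv), ClCH2CH2Cl, 75 °C, 4 h; then ice-water
Reagents that add atoms: phosphorus oxybromide (phosphoryl tribromide), O=P(Br)(Br)Br
Why: Deoxybromination of a lactam by Vilsmeier-type O-activation (the 2-pyridone → 2-bromopyridine reaction type applied to a 3-pyrrolin-2-one), in which O-phosphorylation gives imidate salt 6, bromide adds at C2 and expels dibromophosphate to give the cyclic imidoyl bromide 7, and prototropic shift of the doubly activated benzylic C–H aromatises it to the 1H-pyrrole, removing the only stereocentre; the aryl methyl ether and all C–Br bonds are inert.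

**Step 4**
Reactants: 8 2,3,4-tribromo-5-(3,5-dibromo-2-methoxyphenyl)-1H-pyrrole
Product: 10 pentabromopseudilin [2,4-dibromo-6-(3,4,5-tribromo-1H-pyrrol-2-yl)phenol], via aryloxydibromoborane 9 (not isolated)
Conditions: BBr3 (3 equiv), CH2Cl2, −78 °C → rt; then H2O
Reagents that add atoms: none
Why: Lewis-acid aryl methyl ether cleavage (BBr3 O-demethylation), in which boron coordinates the methoxy oxygen, bromide removes the methyl group by SN2 and the resulting aryloxyborane 9 is hydrolysed on work-up, while aryl and pyrrolyl C–Br bonds and the pyrrole N–H are untouched; no stereocentre is involved.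

**Compound list**
1 | 2,3-dibromomaleimide (3,4-dibromo-1H-pyrrole-2,5-dione) | O=C1NC(=O)C(Br)=C1Br | starting material
2 | 3,4-dibromo-5-hydroxy-1,5-dihydro-2H-pyrrol-2-one (racemic) | O=C1NC(O)C(Br)=C1Br | intermediate
3 | 2,4-dibromoanisole (2,4-dibromo-1-methoxybenzene) | COc1ccc(Br)cc1Br | starting material
4 | 3,4-dibromo-2-oxo-2H-pyrrol-1-ium triflate (N-acyliminium ion, not isolated) | O=C1C(Br)=C(Br)C=[NH+]1.[O-]S(=O)(=O)C(F)(F)F | intermediate
5 | 3,4-dibromo-5-(3,5-dibromo-2-methoxyphenyl)-1,5-dihydro-2H-pyrrol-2-one (racemic) | COc1c(Br)cc(Br)cc1C1NC(=O)C(Br)=C1Br | intermediate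
6 | 3,4-dibromo-2-(3,5-dibromo-2-methoxyphenyl)-5-[(dibromophosphoryl)oxy]-2H-pyrrol-1-ium bromide (racemic, not isolated) | COc1c(Br)cc(Br)cc1C1[NH+]=C(OP(=O)(Br)Br)C(Br)=C1Br.[Br-] | intermediate
7 | 3,4,5-tribromo-2-(3,5-dibromo-2-methoxyphenyl)-2H-pyrrole (racemic, not isolated) | COc1c(Br)cc(Br)cc1C1N=C(Br)C(Br)=C1Br | intermediate
8 | 2,3,4-tribromo-5-(3,5-dibromo-2-methoxyphenyl)-1H-pyrrole (pentabromopseudilin methyl ether) | COc1c(Br)cc(Br)cc1-c1[nH]c(Br)c(Br)c1Br | intermediate
9 | dibromo[2,4-dibromo-6-(3,4,5-tribromo-1H-pyrrol-2-yl)phenoxy]borane (not isolated) | BrB(Br)Oc1c(Br)cc(Br)cc1-c1[nH]c(Br)c(Br)c1Br | intermediate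
10 | pentabromopseudilin, 2,4-dibromo-6-(3,4,5-tribromo-1H-pyrrol-2-yl)phenol (achiral) | Oc1c(Br)cc(Br)cc1-c1[nH]c(Br)c(Br)c1Br | target

**Summary**
Total step count: 4. Longest linear sequence: 4 steps (1 → 2 → 5 → 8 → 10); compound 3 is a commercial partner that enters in step 2.

**Three steps most likely to fail, with fallbacks**

Step 2 (the proposed new method) is the most uncertain. The ion 4 may oligomerise, or the doubly brominated anisole may be too weak a π-nucleophile. The fallback uses only known chemistry and sets out from 3. Electrophilic iodination at C6 (NIS, cat. TfOH, MeCN, rt) gives 1,5-dibromo-3-iodo-2-methoxybenzene F1. A C–I-selective Suzuki–Miyaura coupling with (1-Boc-pyrrol-2-yl)boronic acid (Pd(PPh3)4, Na2CO3, DME/H2O, 50 °C) gives tert-butyl 2-(3,5-dibromo-2-methoxyphenyl)-1H-pyrrole-1-carboxylate F2. NaOMe in MeOH/THF removes the Boc group to give 2-(3,5-dibromo-2-methoxyphenyl)-1H-pyrrole F3. NBS (3.0 equiv, THF, −78 → 0 °C) then brominates the three free pyrrole positions; the anisole ring has no activated free site. The sequence comes back to the route at 8, which enters step 4.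

Step 3 is second. The electron-poor N–H lactam may be activated sluggishly, or the reaction may stall at the aromatic pyrrol-2-yl phosphate. The fallback sets out from 5 and replaces the C=O → C–Br conversion by C=O → C–H followed by electrophilic bromination. BH3·SMe2 (THF, reflux; MeOH/HCl work-up) reduces the lactam to 3,4-dibromo-2-(3,5-dibromo-2-methoxyphenyl)-2,5-dihydro-1H-pyrrole F4. DDQ (toluene, rt) dehydrogenates it to 3,4-dibromo-2-(3,5-dibromo-2-methoxyphenyl)-1H-pyrrole F5. NBS (1.0 equiv, THF, −78 °C) brominates the single free pyrrole position C5, and the sequence comes back to the route at 8.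

Step 1 is third. Possible failures are over-reduction through the ring-opened aldehyde, hydride conjugate addition with loss of bromide, or an unreactive imide anion. The fallback sets out from 1 and uses N-acyl activation instead of the free imide. Boc2O with cat. DMAP in MeCN gives tert-butyl 3,4-dibromo-2,5-dioxo-2,5-dihydro-1H-pyrrole-1-carboxylate F6. Its non-acidic, more electrophilic imide is reduced by DIBAL-H (CH2Cl2, −78 °C) to tert-butyl 3,4-dibromo-2-hydroxy-5-oxo-2,5-dihydro-1H-pyrrole-1-carboxylate F7. TFA (CH2Cl2, 0 °C; aqueous work-up) removes the Boc group, and the sequence comes back to the route at 2.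

**Further compounds**
F1 | step 2 | 1,5-dibromo-3-iodo-2-methoxybenzene (2,4-dibromo-6-iodoanisole) | COc1c(Br)cc(Br)cc1I
F2 | step 2 | tert-butyl 2-(3,5-dibromo-2-methoxyphenyl)-1H-pyrrole-1-carboxylate | COc1c(Br)cc(Br)cc1-c1cccn1C(=O)OC(C)(C)C
F3 | step 2 | 2-(3,5-dibromo-2-methoxyphenyl)-1H-pyrrole | COc1c(Br)cc(Br)cc1-c1ccc[nH]1
F4 | step 3 | 3,4-dibromo-2-(3,5-dibromo-2-methoxyphenyl)-2,5-dihydro-1H-pyrrole (racemic) | COc1c(Br)cc(Br)cc1C1NCC(Br)=C1Br
F5 | step 3 | 3,4-dibromo-2-(3,5-dibromo-2-methoxyphenyl)-1H-pyrrole | COc1c(Br)cc(Br)cc1-c1[nH]cc(Br)c1Br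
F6 | step 1 | tert-butyl 3,4-dibromo-2,5-dioxo-2,5-dihydro-1H-pyrrole-1-carboxylate | CC(C)(C)OC(=O)N1C(=O)C(Br)=C(Br)C1=O
F7 | step 1 | tert-butyl 3,4-dibromo-2-hydroxy-5-oxo-2,5-dihydro-1H-pyrrole-1-carboxylate (racemic) | CC(C)(C)OC(=O)N1C(O)C(Br)=C(Br)C1=O
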